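Retrosynthesis: the ten benzyl ethers come off last; the C1–C2 bond of the propan-2-ol chain (C1 = CH carrying the catechol ring and flavan C8, C2 = carbinol carbon) is cut as a 1,2-metallate rearrangement between an α-lithiated 2-arylethyl benzoate (C2) and a diarylmethyl pinacol boronate (C1). C1–B then goes back to C1–O, and C1–C8 to an 8-lithioflavan plus an aldehyde.
Enabling feature: C2 carries the only oxygen of the chain, so it can hold lithium and an O-leaving group at once (a carbenoid, polarity reversal of a carbinol carbon); C1 is benzylic to both the catechol ring and ring A, so it holds boron and migrates with retention.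
Forward: (+)-catechin gives rings A, B and C intact; benzylation, C8 bromination, aryllithium addition to 3,4-bis(benzyloxy)benzaldehyde, oxidation, asymmetric hydrogenation, carbamate and lithiation–borylation give boronate 13. 1,3,5-Tris(benzyloxy)benzene gives benzoate 18; 18 and 13 are joined in step 12; hydrogenolysis ends the route. No ring is formed.
Stereochemistry: flavan C2 (R) and C3 (S) come from catechin; C1 comes from a catalyst-controlled ketone hydrogenation and is carried through two stereospecific 1,2-shifts; C2 comes from (+)-sparteine-mediated deprotonation.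

Key step: step 12

Remark: C1, C2, C3 are the chain carbons; "penta-O-benzylcatechin-8-yl" means (2R,3S)-3,5,7-tris(benzyloxy)-2-[3,4-bis(benzyloxy)phenyl]chroman-8-yl. It is assumed that pinacol boron reagents capture the α-lithiated carbamate and benzoate with retention.

Step 1
Reactants: 1 (+)-catechin
Product: 2 5,7,3',4'-tetra-O-benzyl-(+)-catechin
Conditions: BnBr (4.4 equiv), K2CO3, DMF, 0 °C to rt, argon
Reagents that add atoms: benzyl bromide, BrCc1ccccc1
Why: Williamson etherification in which carbonate deprotonates only the four phenols, so the C3 alcohol stays free and neither stereocentre is touched.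

Step 2
Reactants: 2 5,7,3',4'-tetra-O-benzyl-(+)-catechin
Product: 3 penta-O-benzyl-(+)-catechin
Conditions: NaH (1.5 equiv), BnBr (1.3 equiv), Bu4NI (cat.), DMF, 0 °C to rt
Reagents that add atoms: benzyl bromide, BrCc1ccccc1
Why: Williamson etherification of the C3 alkoxide; with no free phenol left ring C cannot open, so both stereocentres persist.

Step 3
Reactants: 3 penta-O-benzyl-(+)-catechin
Product: 4 8-bromo-penta-O-benzyl-(+)-catechin
Conditions: NBS (1.0 equiv), CH2Cl2, −78 °C to rt
Reagents that add atoms: N-bromosuccinimide, O=C1CCC(=O)N1Br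
Why: Electrophilic aromatic bromination of the most electron-rich ring (ring A), which in 5,7-di-O-benzylflavans takes place at C8 in preference to C6.

Step 4
Reactants: 4 8-bromo-penta-O-benzyl-(+)-catechin; 5 3,4-bis(benzyloxy)benzaldehyde
Product: 7 [3,4-bis(benzyloxy)phenyl](penta-O-benzylcatechin-8-yl)methanol (both epimers at the carbinol carbon), via 8-lithioflavan 6 (not isolated)
Conditions: nBuLi (1.05 equiv), THF, −78 °C; 5 (1.2 equiv), −78 to 0 °C; H2O
Reagents that add atoms: none
Why: Bromine–lithium exchange followed by 1,2-addition of the aryllithium to the aldehyde; the new carbinol centre forms without control and is erased in step 5.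

Step 5
Reactants: 7 [3,4-bis(benzyloxy)phenyl](penta-O-benzylcatechin-8-yl)methanol
Product: 8 [3,4-bis(benzyloxy)phenyl](penta-O-benzylcatechin-8-yl)methanone
Conditions: Dess–Martin periodinane (1.3 equiv), pyridine, CH2Cl2, 0 °C to rt
Reagents that add atoms: none
Why: Dess–Martin oxidation of a doubly benzylic alcohol under buffered conditions that should not ionise the electron-rich benzhydrol; both epimers converge on one ketone.

Step 6
Reactants: 8 [3,4-bis(benzyloxy)phenyl](penta-O-benzylcatechin-8-yl)methanone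
Product: 9 (S)-[3,4-bis(benzyloxy)phenyl](penta-O-benzylcatechin-8-yl)methanol
Conditions: H2 (8 atm), trans-RuCl2[(S)-xylbinap][(S)-daipen] (1 mol %), KOtBu (4 mol %), iPrOH/toluene, 30 °C
Reagents that add atoms: none
Why: Noyori asymmetric hydrogenation; ring A, twisted out of the carbonyl plane by O1 and the 7-benzyloxy group, should play the part of the non-conjugated substituent as in ortho-substituted benzophenones, so the (S),(S) catalyst should give the S carbinol under catalyst control.

Step 7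
Reactants: 9 (S)-[3,4-bis(benzyloxy)phenyl](penta-O-benzylcatechin-8-yl)methanol
Product: 10 (S)-[3,4-bis(benzyloxy)phenyl](penta-O-benzylcatechin-8-yl)methyl N,N-diisopropylcarbamate
Conditions: NaH (1.5 equiv), THF, 0 °C; N,N-diisopropylcarbamoyl chloride (1.3 equiv), 0 to 50 °C
Reagents that add atoms: N,N-diisopropylcarbamoyl chloride, CC(C)N(C(C)C)C(Cl)=O
Why: O-Carbamoylation of the sodium alkoxide (nucleophilic acyl substitution); no bond to C1 is broken and no acid is present, so the configuration is kept.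

Step 8
Reactants: 10 (S)-[3,4-bis(benzyloxy)phenyl](penta-O-benzylcatechin-8-yl)methyl N,N-diisopropylcarbamate
Product: 13 2-{(S)-[3,4-bis(benzyloxy)phenyl](penta-O-benzylcatechin-8-yl)methyl}-4,4,5,5-tetramethyl-1,3,2-dioxaborolane, via lithiated carbamate 11 (not isolated), via borohydride complex 12 (not isolated)
Conditions: sBuLi (1.3 equiv), Et2O, −78 °C, 1 h; pinacolborane (1.5 equiv), −78 °C, 1 h, then rt, 12 h
Reagents that add atoms: pinacolborane, B1OC(C)(C)C(C)(C)O1
Why: Proposed new method: carbamate-directed removal of the C1 proton gives an α-lithiated carbamate that should keep its configuration at −78 °C, because lithium is chelated by the carbamate carbonyl and the 7-benzyloxy oxygen and the twisted ring A cannot delocalise the carbanion; pinacolborane captures it with retention and hydride then shifts from boron to C1 anti to the departing carbamate (inversion), so boron ends where oxygen was; the closest known reaction type is the lithiation–borylation of secondary 1-arylalkyl carbamates with pinacolborane (1,2-hydride shift in the borohydride complex).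

Step 9
Reactants: 14 1,3,5-tris(benzyloxy)benzene
Product: 15 2-bromo-1,3,5-tris(benzyloxy)benzene
Conditions: NBS (1.0 equiv), CH2Cl2, −20 °C
Reagents that add atoms: N-bromosuccinimide, O=C1CCC(=O)N1Br
Why: Electrophilic aromatic bromination of a symmetric arene whose three free positions are equivalent; one equivalent of reagent at low temperature should stop at the monobromide.

Step 10
Reactants: 15 2-bromo-1,3,5-tris(benzyloxy)benzene
Product: 17 2-[2,4,6-tris(benzyloxy)phenyl]ethanol, via aryllithium 16 (not isolated)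
Conditions: tBuLi (2.0 equiv), THF, −78 °C; oxirane (5 equiv), −78 to 0 °C; H2O
Reagents that add atoms: oxirane, C1CO1
Why: Bromine–lithium exchange (the second equivalent of tBuLi destroys tBuBr) followed by SN2 opening of oxirane by the electron-rich aryllithium.

Step 11
Reactants: 17 2-[2,4,6-tris(benzyloxy)phenyl]ethanol
Product: 18 2-[2,4,6-tris(benzyloxy)phenyl]ethyl 2,4,6-triisopropylbenzoate
Conditions: 2,4,6-triisopropylbenzoic acid (1.2 equiv), PPh3, DIAD, THF, 0 °C to rt
Reagents that add atoms: 2,4,6-triisopropylbenzoic acid, CC(C)c1cc(C(C)C)c(c(C(C)C)c1)C(O)=O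
Why: Mitsunobu esterification of a primary alcohol with the hindered acid, which installs the directing and leaving group for step 12.

Step 12
Reactants: 18 2-[2,4,6-tris(benzyloxy)phenyl]ethyl 2,4,6-triisopropylbenzoate; 13 2-{(S)-[3,4-bis(benzyloxy)phenyl](penta-O-benzylcatechin-8-yl)methyl}-4,4,5,5-tetramethyl-1,3,2-dioxaborolane
Product: 22 (1S,2S)-1-[3,4-bis(benzyloxy)phenyl]-1-(penta-O-benzylcatechin-8-yl)-3-[2,4,6-tris(benzyloxy)phenyl]propan-2-ol, via lithiated benzoate 19 (not isolated), via boronate complex 20 (not isolated), via secondary boronic ester 21 (not isolated)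
Conditions: 18 (1.3 equiv), sBuLi (1.3 equiv), (+)-sparteine (1.3 equiv), Et2O, −78 °C, 5 h; 13 (1.0 equiv) in Et2O/toluene, −78 °C, 2 h, then 40 °C, 16 h; then 2 M NaOH, 30% H2O2, THF, 0 °C to rt
Reagents that add atoms: hydrogen peroxide, OO
Why: sBuLi/(+)-sparteine removes the pro-R hydrogen next to the benzoate oxygen of 18 to give configurationally stable (R)-19; boron of 13 captures it with retention to give complex 20, in which the diarylmethyl group shifts from boron to C2 anti to the departing 2,4,6-triisopropylbenzoate (inversion at C2, retention at C1), and alkaline H2O2 then replaces boron by OH with retention. The closest known reaction type is the lithiation–borylation (Matteson-type 1,2-metallate rearrangement) of sparteine-lithiated primary benzoates and carbamates with secondary benzylic pinacol boronic esters. No ring is closed. C2 is the only new stereocentre and is set by the chiral diamine (reagent control), independently of the existing centres; C1 is transferred unchanged from 13. The step needs α-lithiation of the ester in preference to attack on the aryl benzyl ethers, which pre-complexation of sBuLi to the benzoate carbonyl at −78 °C should secure, and addition to boron in preference to removal of the acidic C1–H of 13, which the low temperature and the Lewis acidity of the boronate should secure.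

Step 13
Reactants: 22 (1S,2S)-1-[3,4-bis(benzyloxy)phenyl]-1-(penta-O-benzylcatechin-8-yl)-3-[2,4,6-tris(benzyloxy)phenyl]propan-2-ol
Product: 23 CNP0175733.2 (target)
Conditions: H2 (1 atm), Pd(OH)2 on carbon, THF/MeOH, rt; filtration under argon, freeze-drying
Reagents that add atoms: none
Why: Hydrogenolysis of the ten O-benzyl groups; the C–O bond of ring C and the non-benzylic C2–OH should survive these neutral conditions, and no stereocentre is involved.

Compound list
1 | (+)-catechin, (2R,3S)-2-(3,4-dihydroxyphenyl)chroman-3,5,7-triol | Oc1cc(O)c2c(c1)O[C@H](c1ccc(O)c(O)c1)[C@@H](O)C2 | starting material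
2 | 5,7,3',4'-tetra-O-benzyl-(+)-catechin | c1c(OCc2ccccc2)cc(OCc2ccccc2)c2c1O[C@H](c1ccc(OCc3ccccc3)c(OCc3ccccc3)c1)[C@@H](O)C2 | intermediate
3 | penta-O-benzyl-(+)-catechin, (2R,3S)-3,5,7-tris(benzyloxy)-2-[3,4-bis(benzyloxy)phenyl]chroman | c1c(OCc2ccccc2)cc(OCc2ccccc2)c2c1O[C@H](c1ccc(OCc3ccccc3)c(OCc3ccccc3)c1)[C@@H](OCc1ccccc1)C2 | intermediate
4 | 8-bromo-penta-O-benzyl-(+)-catechin | Brc1c(OCc2ccccc2)cc(OCc2ccccc2)c2c1O[C@H](c1ccc(OCc3ccccc3)c(OCc3ccccc3)c1)[C@@H](OCc1ccccc1)C2 | intermediate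
5 | 3,4-bis(benzyloxy)benzaldehyde | O=Cc1ccc(OCc2ccccc2)c(OCc2ccccc2)c1 | starting material
6 | 8-lithio-penta-O-benzyl-(+)-catechin | [Li]c1c(OCc2ccccc2)cc(OCc2ccccc2)c2c1O[C@H](c1ccc(OCc3ccccc3)c(OCc3ccccc3)c1)[C@@H](OCc1ccccc1)C2 | intermediate
7 | [3,4-bis(benzyloxy)phenyl](penta-O-benzylcatechin-8-yl)methanol, both carbinol epimers | OC(c1ccc(OCc2ccccc2)c(OCc2ccccc2)c1)c1c(OCc2ccccc2)cc(OCc2ccccc2)c2c1O[C@H](c1ccc(OCc3ccccc3)c(OCc3ccccc3)c1)[C@@H](OCc1ccccc1)C2 | intermediate
8 | [3,4-bis(benzyloxy)phenyl](penta-O-benzylcatechin-8-yl)methanone | O=C(c1ccc(OCc2ccccc2)c(OCc2ccccc2)c1)c1c(OCc2ccccc2)cc(OCc2ccccc2)c2c1O[C@H](c1ccc(OCc3ccccc3)c(OCc3ccccc3)c1)[C@@H](OCc1ccccc1)C2 | intermediate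
9 | (S)-[3,4-bis(benzyloxy)phenyl](penta-O-benzylcatechin-8-yl)methanol | O[C@@H](c1ccc(OCc2ccccc2)c(OCc2ccccc2)c1)c1c(OCc2ccccc2)cc(OCc2ccccc2)c2c1O[C@H](c1ccc(OCc3ccccc3)c(OCc3ccccc3)c1)[C@@H](OCc1ccccc1)C2 | intermediate
10 | (S)-[3,4-bis(benzyloxy)phenyl](penta-O-benzylcatechin-8-yl)methyl N,N-diisopropylcarbamate | CC(C)N(C(C)C)C(=O)O[C@@H](c1ccc(OCc2ccccc2)c(OCc2ccccc2)c1)c1c(OCc2ccccc2)cc(OCc2ccccc2)c2c1O[C@H](c1ccc(OCc3ccccc3)c(OCc3ccccc3)c1)[C@@H](OCc1ccccc1)C2 | intermediate
11 | α-lithiated carbamate (lithium on C1 in place of hydrogen, configuration retained) | CC(C)N(C(C)C)C(=O)O[C@@]([Li])(c1ccc(OCc2ccccc2)c(OCc2ccccc2)c1)c1c(OCc2ccccc2)cc(OCc2ccccc2)c2c1O[C@H](c1ccc(OCc3ccccc3)c(OCc3ccccc3)c1)[C@@H](OCc1ccccc1)C2 | intermediate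
12 | lithium borohydride complex (C1 of 11 bonded to boron of pinacolborane) | [Li+].CC(C)N(C(C)C)C(=O)O[C@@]([BH-]1OC(C)(C)C(C)(C)O1)(c1ccc(OCc2ccccc2)c(OCc2ccccc2)c1)c1c(OCc2ccccc2)cc(OCc2ccccc2)c2c1O[C@H](c1ccc(OCc3ccccc3)c(OCc3ccccc3)c1)[C@@H](OCc1ccccc1)C2 | intermediate
13 | 2-{(S)-[3,4-bis(benzyloxy)phenyl](penta-O-benzylcatechin-8-yl)methyl}-4,4,5,5-tetramethyl-1,3,2-dioxaborolane | CC1(C)OB(OC1(C)C)[C@@H](c1ccc(OCc2ccccc2)c(OCc2ccccc2)c1)c1c(OCc2ccccc2)cc(OCc2ccccc2)c2c1O[C@H](c1ccc(OCc3ccccc3)c(OCc3ccccc3)c1)[C@@H](OCc1ccccc1)C2 | intermediate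
14 | 1,3,5-tris(benzyloxy)benzene | c1c(OCc2ccccc2)cc(OCc2ccccc2)cc1OCc1ccccc1 | starting material
15 | 2-bromo-1,3,5-tris(benzyloxy)benzene | Brc1c(OCc2ccccc2)cc(OCc2ccccc2)cc1OCc1ccccc1 | intermediate
16 | 2,4,6-tris(benzyloxy)phenyllithium | [Li]c1c(OCc2ccccc2)cc(OCc2ccccc2)cc1OCc1ccccc1 | intermediate
17 | 2-[2,4,6-tris(benzyloxy)phenyl]ethanol | OCCc1c(OCc2ccccc2)cc(OCc2ccccc2)cc1OCc1ccccc1 | intermediate
18 | 2-[2,4,6-tris(benzyloxy)phenyl]ethyl 2,4,6-triisopropylbenzoate | CC(C)c1cc(C(C)C)c(c(C(C)C)c1)C(=O)OCCc1c(OCc2ccccc2)cc(OCc2ccccc2)cc1OCc1ccccc1 | intermediate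
19 | (R)-1-lithio-2-[2,4,6-tris(benzyloxy)phenyl]ethyl 2,4,6-triisopropylbenzoate (sparteine complex) | CC(C)c1cc(C(C)C)c(c(C(C)C)c1)C(=O)O[C@@H](Cc1c(OCc2ccccc2)cc(OCc2ccccc2)cc1OCc1ccccc1)[Li] | intermediate
20 | lithium boronate complex (boron of 13 bonded to C2 of 19, benzoate still on C2) | [Li+].CC(C)c1cc(C(C)C)c(c(C(C)C)c1)C(=O)O[C@@H](Cc1c(OCc2ccccc2)cc(OCc2ccccc2)cc1OCc1ccccc1)[B-]1(OC(C)(C)C(C)(C)O1)[C@@H](c1ccc(OCc2ccccc2)c(OCc2ccccc2)c1)c1c(OCc2ccccc2)cc(OCc2ccccc2)c2c1O[C@H](c1ccc(OCc3ccccc3)c(OCc3ccccc3)c1)[C@@H](OCc1ccccc1)C2 | intermediate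
21 | 2-{(1S,2S)-1-[3,4-bis(benzyloxy)phenyl]-1-(penta-O-benzylcatechin-8-yl)-3-[2,4,6-tris(benzyloxy)phenyl]propan-2-yl}-4,4,5,5-tetramethyl-1,3,2-dioxaborolane | CC1(C)OB(OC1(C)C)[C@@H](Cc1c(OCc2ccccc2)cc(OCc2ccccc2)cc1OCc1ccccc1)[C@@H](c1ccc(OCc2ccccc2)c(OCc2ccccc2)c1)c1c(OCc2ccccc2)cc(OCc2ccccc2)c2c1O[C@H](c1ccc(OCc3ccccc3)c(OCc3ccccc3)c1)[C@@H](OCc1ccccc1)C2 | intermediate
22 | (1S,2S)-1-[3,4-bis(benzyloxy)phenyl]-1-(penta-O-benzylcatechin-8-yl)-3-[2,4,6-tris(benzyloxy)phenyl]propan-2-ol | O[C@@H](Cc1c(OCc2ccccc2)cc(OCc2ccccc2)cc1OCc1ccccc1)[C@@H](c1ccc(OCc2ccccc2)c(OCc2ccccc2)c1)c1c(OCc2ccccc2)cc(OCc2ccccc2)c2c1O[C@H](c1ccc(OCc3ccccc3)c(OCc3ccccc3)c1)[C@@H](OCc1ccccc1)C2 | intermediate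
23 | CNP0175733.2, (1S,2S)-1-(3,4-dihydroxyphenyl)-1-[(2R,3S)-2-(3,4-dihydroxyphenyl)-3,5,7-trihydroxychroman-8-yl]-3-(2,4,6-trihydroxyphenyl)propan-2-ol | Oc1cc(O)c(C[C@H](O)[C@@H](c2ccc(O)c(O)c2)c2c(O)cc(O)c3c2O[C@H](c2ccc(O)c(O)c2)[C@@H](O)C3)c(O)c1 | target

Total steps: 13. Longest linear sequence: 10 steps (steps 1 to 8, 12, 13).

Steps most likely to fail

Step 8 (proposed new method). The α-lithiated carbamate may lose its configuration by planarisation before boron captures it, or sBuLi may attack a benzylic OCH2 group; either would erode the C1 centre. The fallback uses known chemistry, sets out from bromide 4 and aldehyde 5 and comes back at boronate 13. Bromine–lithium exchange on 4 (nBuLi, THF, −78 °C) and quench with 2-isopropoxy-4,4,5,5-tetramethyl-1,3,2-dioxaborolane would give 2-(penta-O-benzylcatechin-8-yl)-4,4,5,5-tetramethyl-1,3,2-dioxaborolane F1. Reduction of 5 with NaBH4 would give 3,4-bis(benzyloxy)benzyl alcohol F2, which NaH and N,N-diisopropylcarbamoyl chloride would convert into 3,4-bis(benzyloxy)benzyl N,N-diisopropylcarbamate F3. F3 would be lithiated with sBuLi in the presence of a C2-symmetric bis(oxazoline) ligand such as 2,2-bis[(4S)-4-isopropyl-4,5-dihydrooxazol-2-yl]propane, or its enantiomer if that is the one that leads to the S boronate. The labile benzyllithium–ligand complexes resolve dynamically; F1 is added at −78 °C and, on warming, ring A shifts from boron to carbon with loss of the carbamate to give 13. C1 is then set by the chiral ligand in an aryl 1,2-shift, not by transfer from a carbinol.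

Step 12. Formation of the boronate complex may be slow or reversible because boron in 13 sits next to a 2,6-dioxygenated ring; the lithiated benzoate may instead remove the acidic C1–H of 13 and scramble C1; sBuLi may lithiate a benzyl ether of 18. The fallback sets out from 5, 14 and 3, comes back at 22, and forms the C1–C8 bond instead. Addition of CH2=CHMgBr to 5 would give 1-[3,4-bis(benzyloxy)phenyl]prop-2-en-1-ol F4. Acid-catalysed (TsOH, CH2Cl2) Friedel–Crafts allylation of 14 with F4, through the aryl-stabilised allyl cation attacked at its free terminus, would give (E)-1-[3,4-bis(benzyloxy)phenyl]-3-[2,4,6-tris(benzyloxy)phenyl]prop-1-ene F5. Shi epoxidation with the enantiomer of the fructose-derived ketone (Oxone, 2KHSO5·KHSO4·K2SO4, buffered with K2CO3) would give (2S,3S)-2-[3,4-bis(benzyloxy)phenyl]-3-[2,4,6-tris(benzyloxy)benzyl]oxirane F6. Lewis acid-promoted (BF3·OEt2, CH2Cl2, −78 °C) Friedel–Crafts opening of F6 at its benzylic carbon by C8 of 3, with inversion, would give 22; both chain centres then come from the epoxide.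

Step 6. Both groups on the carbonyl are aryl and the ketone is flanked by two ortho substituents, so the hydrogenation may stall or deliver hydride with poor facial selectivity. The fallback sets out from 4 and comes back at 9. Bromine–lithium exchange on 4 and formylation with DMF would give penta-O-benzylcatechin-8-carbaldehyde F7. Catalytic enantioselective aryl transfer to F7 (3,4-bis(benzyloxy)phenylboronic acid transmetallated with Et2Zn, a chiral β-amino alcohol such as 2-piperidino-1,1,2-triphenylethanol in the enantiomer that leads to the S carbinol, toluene) would give 9; C1 is then set in a C–C bond formation and not in a reduction.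

Further compounds
F1 | step 8 | 2-(penta-O-benzylcatechin-8-yl)-4,4,5,5-tetramethyl-1,3,2-dioxaborolane | CC1(C)OB(OC1(C)C)c1c(OCc2ccccc2)cc(OCc2ccccc2)c2c1O[C@H](c1ccc(OCc3ccccc3)c(OCc3ccccc3)c1)[C@@H](OCc1ccccc1)C2
F2 | step 8 | 3,4-bis(benzyloxy)benzyl alcohol | OCc1ccc(OCc2ccccc2)c(OCc2ccccc2)c1
F3 | step 8 | 3,4-bis(benzyloxy)benzyl N,N-diisopropylcarbamate | CC(C)N(C(C)C)C(=O)OCc1ccc(OCc2ccccc2)c(OCc2ccccc2)c1
F4 | step 12 | 1-[3,4-bis(benzyloxy)phenyl]prop-2-en-1-ol (racemic) | C=CC(O)c1ccc(OCc2ccccc2)c(OCc2ccccc2)c1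
F5 | step 12 | (E)-1-[3,4-bis(benzyloxy)phenyl]-3-[2,4,6-tris(benzyloxy)phenyl]prop-1-ene | C(/C=C/c1ccc(OCc2ccccc2)c(OCc2ccccc2)c1)c1c(OCc2ccccc2)cc(OCc2ccccc2)cc1OCc1ccccc1
F6 | step 12 | (2S,3S)-2-[3,4-bis(benzyloxy)phenyl]-3-[2,4,6-tris(benzyloxy)benzyl]oxirane | C([C@@H]1O[C@H]1c1ccc(OCc2ccccc2)c(OCc2ccccc2)c1)c1c(OCc2ccccc2)cc(OCc2ccccc2)cc1OCc1ccccc1
F7 | step 6 | penta-O-benzylcatechin-8-carbaldehyde | O=Cc1c(OCc2ccccc2)cc(OCc2ccccc2)c2c1O[C@H](c1ccc(OCc3ccccc3)c(OCc3ccccc3)c1)[C@@H](OCc1ccccc1)C2
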